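**One-step world.** Imagine that starting material meets coupling partner, nothing else happens, and partner stays as charged (the pseudo-first-order picture). One time is then enough, and you count how many half-lives fit into the hours. Real partner falls, so you count each hour in proportion to the partner left.

the same everywhere: starting material 0.050 M (in portions, 2)

|  | coupling partner | remark | time |
|---|---|---|---|
| dusk | 0.050 M | the very flask that is asked about, followed so far; portions every 12 h |  |
| summer | 0.025 M | run made earlier; portions every 12 h |  |
| flask | 0.0500 M | the portions of starting material follow each other after 12 h, the first at the start | 25 h |

| run | time / h | starting material / % | single product / % | double product / % |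
|---|---|---|---|---|
| dusk | 1.33 | 49 | 2 | 0 |
| dusk | 2.50 | 46 | 0 | 1 |
| dusk | 4.00 | 47 | 3 | 0 |
| dusk | 5.00 | 46 | 7 | 1 |
| dusk | 6.00 | 44 | 5 | 2 |
| dusk | 8.00 | 43 | 5 | 2 |
| summer | 1.33 | 49 | 0 | 1 |
| summer | 3.00 | 51 | 4 | 0 |
| summer | 6.00 | 46 | 3 | 0 |
| summer | 10.0 | 45 | 2 | 0 |
| summer | 12.0 | 44 | 4 | 0 |
| summer | 20.0 | 89 | 12 | 1 |

(scatter of a reading: 1.5 percentage points)

- steps thought possible: starting material + coupling partner -> single product; coupling partner + single product -> double product; coupling partner + double product -> triple product; coupling partner + triple product -> tetra adduct

* how much starting material there is at 25 h, in percent of the starting material charged
* how much single product there is at 25 h, in percent of the starting material charged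
* how much double product there is at 25 h, in percent of the starting material charged
* how much triple product there is at 25 h, in percent of the starting material charged

**Reading the clock.** In the summer run, the first portion, half of the charge, fell to a reading of 44 % in 12.0 h, which reads as a half-life of 65.1 h at 0.025 M of partner. Scaled to 0.0500 M of partner, this gives 32.5 h, the charged half-life: the half-life of starting material with partner as charged. As a check, it gives 42.2 % at 8.00 h in the dusk run, where the reading is 43 %.

**The decision.** Should you plan on a finished flask at 25 h? That time is shorter than one charged half-life, so no.

The first 12 h count 0.369 half-lives with partner held as charged, leaving 38.7 %. The second portion lifts this to 88.7 %. In the one-step world of this flask the two charges are equal, so you put partner at that same figure of its own charge.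

Held there, the last 13.0 h leave 69.4 %. But partner falls along with starting material, so you take the mean of those two figures as the partner level, and your count leaves 71.3 %. So you charge the recipe as it stands, read at 25 h, and plan to recover about that much starting material.

**The forecast.** The forecast, which finds that “The double-product data are sparse”, gives 73 % of starting material, above your figure, with 22 % single, 4.3 % double and 0.5 % triple product.

**The result.** The flask gives 73.3 % of starting material. It holds 15.3 % of single product. It holds 8.20 % of double product. It holds 2.63 % of triple product.

    starting material + coupling partner → single product (k = 0.428 M⁻¹ h⁻¹)
    coupling partner + single product → double product (k = 1.43 M⁻¹ h⁻¹)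
    coupling partner + double product → triple product (k = 1.04 M⁻¹ h⁻¹)
    coupling partner + triple product → tetra adduct (k = 0.710 M⁻¹ h⁻¹)

**The slowing clock.** In this flask at 13.8 h the half-life of starting material by its own step is already 40 h, longer than your charged half-life of 32.5 h, while partner goes 2.9 times as fast into single product as into double product. The neighbour flask left until 4.0 d has had 2.95 charged half-lives on the plain clock, yet it holds 52.5 % of starting material, with partner at 4.88 % of its own charge.

The numbers in the tables come from a simulation for an exercise, and the scatter is random.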